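**Plan**

- Labdane numbering is used: ring A is C1–C5 plus C10, ring B is C5–C10; C4 bears methyl C18 and carboxyl C19, C10 bears methyl C20, C8 bears methyl C17, and C9 bears the chain C11–C16 with the acetate on C15.
- Enabling feature: the only stereocentres (C4, C5, C10) are contiguous in a trans-decalin, and the quaternary C4 lies inside the four-carbon strand C1–C4 that can join C5 of a C5–C8 diene to C10 of a C9=C10 enal. One intramolecular [4+2] can therefore make C5–C10 and C8–C9 and both rings.
- Retrosynthetic cuts, in order: acetate and ester O-methyl; C12–C13 (B-alkyl Suzuki) and C11=C12 (methylenation of a C8=C9 enal); C5–C10 and C8–C9 (Diels–Alder); C5=C6 (phosphonate olefination); C1–C10 (B-alkyl Suzuki); C3–C4 (malonate allylation).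
- Forward: a methylmalonate is allylated, extended to C11 with an (E)-vinyl iodide, desymmetrised, and its two carboxyl arms become the C5–C8 dienyl group and the ester. Oxidation at C11 gives the trienal, whose cycloaddition closes rings A and B at once. Hydrogenation and dehydrogenation then move the ring B alkene to C8=C9, and C12 plus a second copy of the vinyl iodide complete the chain.
- Stereochemistry: C4 comes from enzymatic desymmetrisation of the prochiral malonate and is relayed to C5 and C10 through the chair tether and the endo transition state. Both E-trisubstituted alkenes come from one syn hydrozirconation. The C8 and C9 centres of the cycloadduct are deleted later.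

Key step: step 13

Assumption: pig liver esterase is taken to treat the long lipophilic chain of the prochiral diester as it treats n-hexyl or n-heptyl in simple dimethyl 2-alkyl-2-methylmalonates and to cleave the pro-S ester group; if it cleaved the pro-R group instead, the acid arm of the half-ester would be reduced (ClCO2Et/Et3N, then NaBH4), which gives the same S hydroxy ester one step earlier.

**Route**

Step 1
Reactants: 1 but-2-yn-1-ol
Product: 2 tert-butyl(but-2-yn-1-yloxy)dimethylsilane
Conditions: TBSCl, imidazole, CH2Cl2, 0 °C to rt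
Reagents that add atoms: tert-butyldimethylsilyl chloride, CC(C)(C)[Si](C)(C)Cl
Why: Imidazole-mediated silylation of a primary alcohol; no stereocentre is involved.

Step 2
Reactants: 2 tert-butyl(but-2-yn-1-yloxy)dimethylsilane
Product: 4 (E)-tert-butyl[(3-iodobut-2-en-1-yl)oxy]dimethylsilane, via alkenylzirconocene chloride 3 (not isolated)
Conditions: Cp2Zr(H)Cl (1.5 equiv), THF, rt to 45 °C; then I2, 0 °C
Reagents that add atoms: iodine, II; Cp2Zr(H)Cl, [H][Zr](Cl)(C1C=CC=C1)C1C=CC=C1 (its metal fragment stays in 3 only)
Why: Hydrozirconation–iodinolysis: syn addition of Zr–H should place zirconium on the less hindered, methyl-bearing alkyne carbon (the excess hydride equilibrates the regioisomers), and iodine replaces zirconium with retention, fixing the E geometry that both trisubstituted alkenes of the route inherit.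

Step 3
Reactants: 4 (E)-tert-butyl[(3-iodobut-2-en-1-yl)oxy]dimethylsilane (the portion needed for step 18)
Product: 5 (E)-3-iodobut-2-en-1-ol
Conditions: Bu4NF, THF, 0 °C
Reagents that add atoms: none
Why: Fluoride-mediated desilylation, to which the vinyl iodide and its geometry are inert.

Step 4
Reactants: 6 dimethyl methylmalonate; 7 allyl bromide
Product: 8 dimethyl 2-methyl-2-(prop-2-en-1-yl)propanedioate
Conditions: NaH, THF, 0 °C to rt
Reagents that add atoms: none
Why: Malonic ester alkylation (SN2 reaction of the sodium enolate with allyl bromide) builds the fully substituted but still prochiral carbon that becomes C4.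

Step 5
Reactants: 8 dimethyl 2-methyl-2-(prop-2-en-1-yl)propanedioate; 4 (E)-tert-butyl[(3-iodobut-2-en-1-yl)oxy]dimethylsilane
Product: 10 dimethyl 2-[(4E)-6-(tert-butyldimethylsilyloxy)-4-methylhex-4-en-1-yl]-2-methylpropanedioate, via B-alkyl-9-BBN adduct 9 (not isolated)
Conditions: 9-BBN, THF, rt; then 4, Pd(dppf)Cl2 (5 mol%), AsPh3, Cs2CO3, DMF/H2O, rt
Reagents that add atoms: 9-borabicyclo[3.3.1]nonane (9-BBN), [H]B1C2CCCC1CCC2 (its atoms stay in 9 only)
Why: Anti-Markovnikov hydroboration of the terminal alkene by 9-BBN (esters are inert) followed by B-alkyl Suzuki–Miyaura coupling, which forms C1–C10 with retention of the E geometry of the iodide; the product is still achiral.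

Step 6
Reactants: 10 dimethyl 2-[(4E)-6-(tert-butyldimethylsilyloxy)-4-methylhex-4-en-1-yl]-2-methylpropanedioate
Product: 11 (2R,6E)-8-(tert-butyldimethylsilyloxy)-2-(methoxycarbonyl)-2,6-dimethyloct-6-enoic acid
Conditions: pig liver esterase, 0.1 M NaH2PO4/Na2HPO4 buffer pH 7.5, DMSO (10%), 25 °C
Reagents that add atoms: water, O
Why: Enzymatic desymmetrisation by enantiotopic-group-selective ester hydrolysis: the esterase should cleave the pro-S methoxycarbonyl group, as it does when a long lipophilic alkyl group stands beside the 2-methyl group, and this single event creates the C4 stereocentre (R in the half-ester) from which all others derive.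

Step 7
Reactants: 11 (2R,6E)-8-(tert-butyldimethylsilyloxy)-2-(methoxycarbonyl)-2,6-dimethyloct-6-enoic acid
Product: 12 (2S,6E)-8-(tert-butyldimethylsilyloxy)-2-(hydroxymethyl)-2,6-dimethyloct-6-enoic acid
Conditions: LiBH4 (3 equiv), THF, 0 to 45 °C; then 10% citric acid
Reagents that add atoms: none
Why: Chemoselective borohydride reduction: the acid is first converted into its lithium carboxylate, which LiBH4 does not reduce, so only the methyl ester arm becomes CH2OH, and the quaternary centre (no α-hydrogen) keeps its configuration, the descriptor changing to S only because the priorities of the two arms are exchanged.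

Step 8
Reactants: 12 (2S,6E)-8-(tert-butyldimethylsilyloxy)-2-(hydroxymethyl)-2,6-dimethyloct-6-enoic acid
Product: 13 methyl (2S,6E)-8-(tert-butyldimethylsilyloxy)-2-(hydroxymethyl)-2,6-dimethyloct-6-enoate
Conditions: TMSCHN2, toluene/MeOH, 0 °C
Reagents that add atoms: (trimethylsilyl)diazomethane, C[Si](C)(C)C=[N+]=[N-]
Why: Diazoalkane O-methylation of a carboxylic acid takes place at the carboxylate oxygen and is therefore indifferent to the neopentyl hindrance; the primary alcohol is not methylated under these conditions.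

Step 9
Reactants: 13 methyl (2S,6E)-8-(tert-butyldimethylsilyloxy)-2-(hydroxymethyl)-2,6-dimethyloct-6-enoate
Product: 14 methyl (2S,6E)-8-(tert-butyldimethylsilyloxy)-2-formyl-2,6-dimethyloct-6-enoate
Conditions: Dess–Martin periodinane, CH2Cl2, rt
Reagents that add atoms: none
Why: Dess–Martin oxidation of the neopentyl primary alcohol gives an aldehyde that cannot enolise or epimerise because its α-carbon is quaternary, while the silyl ether and the alkene are inert.

Step 10
Reactants: 14 methyl (2S,6E)-8-(tert-butyldimethylsilyloxy)-2-formyl-2,6-dimethyloct-6-enoate; 15 diethyl (E)-but-2-en-1-ylphosphonate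
Product: 16 methyl (2S,3E,5E)-2-[(4E)-6-(tert-butyldimethylsilyloxy)-4-methylhex-4-en-1-yl]-2-methylhepta-3,5-dienoate
Conditions: 15, n-BuLi, THF/DMPU, −78 °C; then 14, −78 °C to rt
Reagents that add atoms: none
Why: Horner–Wadsworth–Emmons olefination with an allylic phosphonate carbanion, which adds through its α-carbon to the hindered, non-enolisable aldehyde and eliminates lithium diethyl phosphate to give C5=C6 with E geometry (bulky quaternary carbon anti to the propenyl group), the E crotyl alkene being carried over unchanged.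

Step 11
Reactants: 16 methyl (2S,3E,5E)-2-[(4E)-6-(tert-butyldimethylsilyloxy)-4-methylhex-4-en-1-yl]-2-methylhepta-3,5-dienoate
Product: 17 methyl (2S,3E,5E)-2-[(4E)-6-hydroxy-4-methylhex-4-en-1-yl]-2-methylhepta-3,5-dienoate
Conditions: Bu4NF, THF, 0 °C
Reagents that add atoms: none
Why: Fluoride-mediated cleavage of the primary allylic silyl ether, to which the ester and the diene are inert.

Step 12
Reactants: 17 methyl (2S,3E,5E)-2-[(4E)-6-hydroxy-4-methylhex-4-en-1-yl]-2-methylhepta-3,5-dienoate
Product: 18 methyl (2S,3E,5E)-2-methyl-2-[(4E)-4-methyl-6-oxohex-4-en-1-yl]hepta-3,5-dienoate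
Conditions: MnO2, CH2Cl2, rt
Reagents that add atoms: none
Why: Chemoselective MnO2 oxidation of the allylic alcohol stops at the (E)-enal and leaves the diene and the alkene geometry untouched.

Step 13
Reactants: 18 methyl (2S,3E,5E)-2-methyl-2-[(4E)-4-methyl-6-oxohex-4-en-1-yl]hepta-3,5-dienoate
Product: 19 methyl (1S,4aS,5S,6S,8aR)-5-formyl-1,4a,6-trimethyl-1,2,3,4,4a,5,6,8a-octahydronaphthalene-1-carboxylate (labdane numbering: 4α-methyl, 4β-ester, 5α-H, 8β-methyl, 9β-formyl, 10β-methyl, C6=C7)
Conditions: Me2AlCl (1.2 equiv), CH2Cl2, −78 to −20 °C; then aqueous HCl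
Reagents that add atoms: none
Why: Me2AlCl binds the formyl oxygen and lowers the LUMO of the C9=C10 enal, so that a concerted but asynchronous [4+2] with the C5–C8 diene sets in at low temperature, the C5–C10 bond running ahead of C8–C9; the closest known reaction type is the Lewis acid-promoted type 1 intramolecular Diels–Alder reaction of 1,7,9-decatrienes with a terminal acceptor, which gives trans-fused octalins. Ring B closes as the new cyclohexene of the cycloaddition (bonds C5–C10 and C8–C9), and ring A closes as the six-membered tether ring through the same C5–C10 bond, with C1–C4 folded as a chair. C5 and C10 become trans because the formyl group sits endo while the C1 strand of the (E)-enal is exo, which also places the C10 methyl and the C9 formyl group cis; C9 (formyl β) follows from the endo mode and C8 (methyl β) from the (E,E)-diene geometry. The step needs endo selectivity and discrimination of the two diene faces by C4: Lewis acid complexation strengthens the endo preference, and in the chair tether the flat methoxycarbonyl group rather than the C4 methyl should take the axial site that is 1,3-related to the C10 methyl, which translates 4S into 5R,10S. Only a slight excess of Lewis acid is used so that the ester stays largely uncomplexed and small, and the minor adduct from the other diene face would be removed by chromatography.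

Step 14
Reactants: 19 methyl (1S,4aS,5S,6S,8aR)-5-formyl-1,4a,6-trimethyl-1,2,3,4,4a,5,6,8a-octahydronaphthalene-1-carboxylate
Product: 20 methyl (1S,4aS,5S,6S,8aR)-5-formyl-1,4a,6-trimethyldecahydronaphthalene-1-carboxylate
Conditions: H2 (1 atm), 10% Pd/C, EtOAc, rt
Reagents that add atoms: none
Why: Heterogeneous catalytic hydrogenation reduces the cis-disubstituted C6=C7 alkene much faster than the aldehyde or the ester; no stereocentre is created and those present are not touched.

Step 15
Reactants: 20 methyl (1S,4aS,5S,6S,8aR)-5-formyl-1,4a,6-trimethyldecahydronaphthalene-1-carboxylate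
Product: 21 methyl (1S,4aS,6S,8aR)-5-[(tert-butyldimethylsilyloxy)methylidene]-1,4a,6-trimethyldecahydronaphthalene-1-carboxylate (E/Z mixture at the enol ether)
Conditions: TBSOTf, Et3N, CH2Cl2, 0 °C to rt
Reagents that add atoms: tert-butyldimethylsilyl trifluoromethanesulfonate, CC(C)(C)[Si](C)(C)OS(=O)(=O)C(F)(F)F
Why: Soft enolisation (O-silylation of the aldehyde and loss of the axial C9 hydrogen) gives the silyl enol ether regiospecifically because the ester has no α-hydrogen; the C9 centre of the cycloadduct is erased on purpose.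

Step 16
Reactants: 21 methyl (1S,4aS,6S,8aR)-5-[(tert-butyldimethylsilyloxy)methylidene]-1,4a,6-trimethyldecahydronaphthalene-1-carboxylate
Product: 22 methyl (1S,4aS,8aR)-5-formyl-1,4a,6-trimethyl-1,2,3,4,4a,7,8,8a-octahydronaphthalene-1-carboxylate
Conditions: Pd(OAc)2 (1.1 equiv), MeCN, 40 °C
Reagents that add atoms: none
Why: Saegusa–Ito oxidation: Pd(OAc)2 should palladate the enol ether at C9 from the α face, away from the axial methyl groups on C10 and C8, and syn β-hydride elimination of the cis C8 hydrogen then gives the tetrasubstituted C8=C9 enal and zerovalent palladium, removing the C8 centre as well.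

Step 17
Reactants: 22 methyl (1S,4aS,8aR)-5-formyl-1,4a,6-trimethyl-1,2,3,4,4a,7,8,8a-octahydronaphthalene-1-carboxylate
Product: 23 methyl (1S,4aS,8aR)-5-ethenyl-1,4a,6-trimethyl-1,2,3,4,4a,7,8,8a-octahydronaphthalene-1-carboxylate
Conditions: Ph3PCH3Br, KOtBu, THF, 0 °C to rt
Reagents that add atoms: methyltriphenylphosphonium bromide, C[P+](c1ccccc1)(c1ccccc1)c1ccccc1.[Br-]
Why: Wittig methylenation with the unstabilised ylide tolerates tetrasubstituted cyclohexenecarbaldehydes flanked by a quaternary carbon and does not touch the hindered ester; it adds C12 and forms no stereocentre.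

Step 18
Reactants: 23 methyl (1S,4aS,8aR)-5-ethenyl-1,4a,6-trimethyl-1,2,3,4,4a,7,8,8a-octahydronaphthalene-1-carboxylate; 5 (E)-3-iodobut-2-en-1-ol
Product: 25 methyl (1S,4aS,8aR)-5-[(3E)-5-hydroxy-3-methylpent-3-en-1-yl]-1,4a,6-trimethyl-1,2,3,4,4a,7,8,8a-octahydronaphthalene-1-carboxylate, via B-alkyl-9-BBN adduct 24 (not isolated)
Conditions: 9-BBN, THF, rt; then 5, Pd(dppf)Cl2 (5 mol%), AsPh3, Cs2CO3, DMF/H2O, rt
Reagents that add atoms: 9-borabicyclo[3.3.1]nonane (9-BBN), [H]B1C2CCCC1CCC2 (its atoms stay in 24 only)
Why: Hydroboration/B-alkyl Suzuki–Miyaura coupling: 9-BBN adds only to the monosubstituted vinyl group (boron on C12, the tetrasubstituted C8=C9 bond being inert), and the palladium-catalysed coupling proceeds with retention, so the 13E geometry is that of the iodide.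

Step 19
Reactants: 25 methyl (1S,4aS,8aR)-5-[(3E)-5-hydroxy-3-methylpent-3-en-1-yl]-1,4a,6-trimethyl-1,2,3,4,4a,7,8,8a-octahydronaphthalene-1-carboxylate
Product: 26 (1S,4aS,8aR)-5-[(3E)-5-hydroxy-3-methylpent-3-en-1-yl]-1,4a,6-trimethyl-1,2,3,4,4a,7,8,8a-octahydronaphthalene-1-carboxylic acid
Conditions: NaSEt, DMF, 100 °C; then aqueous HCl
Reagents that add atoms: none
Why: SN2 dealkylation of the methyl ester by thiolate at the O-methyl carbon is the established way around an axial, neopentyl carbonyl group that resists saponification; the alkenes and the allylic alcohol are inert and no stereocentre is affected.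

Step 20
Reactants: 26 (1S,4aS,8aR)-5-[(3E)-5-hydroxy-3-methylpent-3-en-1-yl]-1,4a,6-trimethyl-1,2,3,4,4a,7,8,8a-octahydronaphthalene-1-carboxylic acid
Product: 27 (1S,4aS,8aR)-5-[(3E)-5-acetoxy-3-methylpent-3-en-1-yl]-1,4a,6-trimethyl-1,2,3,4,4a,7,8,8a-octahydronaphthalene-1-carboxylic acid (CNP0326733.1; labdane numbering 4S,5R,10S)
Conditions: Ac2O, pyridine, DMAP (cat.), CH2Cl2, 0 °C to rt; aqueous work-up
Reagents that add atoms: acetic anhydride, CC(=O)OC(C)=O
Why: DMAP-catalysed acetylation of the primary allylic alcohol; the hindered tertiary carboxylic acid is not esterified, and any mixed anhydride it forms is hydrolysed during the aqueous work-up.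

**Compound list**

1 | but-2-yn-1-ol | CC#CCO | starting material
2 | tert-butyl(but-2-yn-1-yloxy)dimethylsilane | CC#CCO[Si](C)(C)C(C)(C)C | intermediate
3 | chlorobis(cyclopentadienyl)[(E)-4-(tert-butyldimethylsilyloxy)but-2-en-2-yl]zirconium | C/C(=C\CO[Si](C)(C)C(C)(C)C)[Zr](Cl)(C1C=CC=C1)C1C=CC=C1 | intermediate
4 | (E)-tert-butyl[(3-iodobut-2-en-1-yl)oxy]dimethylsilane | C/C(I)=C\CO[Si](C)(C)C(C)(C)C | intermediate
5 | (E)-3-iodobut-2-en-1-ol | C/C(I)=C\CO | intermediate
6 | dimethyl methylmalonate | COC(=O)C(C)C(=O)OC | starting material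
7 | allyl bromide | C=CCBr | starting material
8 | dimethyl 2-methyl-2-(prop-2-en-1-yl)propanedioate | COC(=O)C(C)(CC=C)C(=O)OC | intermediate
9 | dimethyl 2-[3-(9-borabicyclo[3.3.1]nonan-9-yl)propyl]-2-methylpropanedioate | COC(=O)C(C)(CCCB1C2CCCC1CCC2)C(=O)OC | intermediate
10 | dimethyl 2-[(4E)-6-(tert-butyldimethylsilyloxy)-4-methylhex-4-en-1-yl]-2-methylpropanedioate | COC(=O)C(C)(CCC/C(C)=C/CO[Si](C)(C)C(C)(C)C)C(=O)OC | intermediate
11 | (2R,6E)-8-(tert-butyldimethylsilyloxy)-2-(methoxycarbonyl)-2,6-dimethyloct-6-enoic acid | COC(=O)[C@@](C)(C(=O)O)CCC/C(C)=C/CO[Si](C)(C)C(C)(C)C | intermediate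
12 | (2S,6E)-8-(tert-butyldimethylsilyloxy)-2-(hydroxymethyl)-2,6-dimethyloct-6-enoic acid | OC[C@@](C)(C(=O)O)CCC/C(C)=C/CO[Si](C)(C)C(C)(C)C | intermediate
13 | methyl (2S,6E)-8-(tert-butyldimethylsilyloxy)-2-(hydroxymethyl)-2,6-dimethyloct-6-enoate | OC[C@@](C)(C(=O)OC)CCC/C(C)=C/CO[Si](C)(C)C(C)(C)C | intermediate
14 | methyl (2S,6E)-8-(tert-butyldimethylsilyloxy)-2-formyl-2,6-dimethyloct-6-enoate | O=C[C@@](C)(C(=O)OC)CCC/C(C)=C/CO[Si](C)(C)C(C)(C)C | intermediate
15 | diethyl (E)-but-2-en-1-ylphosphonate | CCOP(=O)(C/C=C/C)OCC | starting material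
16 | methyl (2S,3E,5E)-2-[(4E)-6-(tert-butyldimethylsilyloxy)-4-methylhex-4-en-1-yl]-2-methylhepta-3,5-dienoate | C/C=C/C=C/[C@@](C)(C(=O)OC)CCC/C(C)=C/CO[Si](C)(C)C(C)(C)C | intermediate
17 | methyl (2S,3E,5E)-2-[(4E)-6-hydroxy-4-methylhex-4-en-1-yl]-2-methylhepta-3,5-dienoate | C/C=C/C=C/[C@@](C)(C(=O)OC)CCC/C(C)=C/CO | intermediate
18 | methyl (2S,3E,5E)-2-methyl-2-[(4E)-4-methyl-6-oxohex-4-en-1-yl]hepta-3,5-dienoate | C/C=C/C=C/[C@@](C)(C(=O)OC)CCC/C(C)=C/C=O | intermediate
19 | methyl (1S,4aS,5S,6S,8aR)-5-formyl-1,4a,6-trimethyl-1,2,3,4,4a,5,6,8a-octahydronaphthalene-1-carboxylate | O=C[C@H]1[C@@H](C)C=C[C@H]2[C@@](C)(C(=O)OC)CCC[C@]12C | intermediate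
20 | methyl (1S,4aS,5S,6S,8aR)-5-formyl-1,4a,6-trimethyldecahydronaphthalene-1-carboxylate | O=C[C@H]1[C@@H](C)CC[C@H]2[C@@](C)(C(=O)OC)CCC[C@]12C | intermediate
21 | methyl (1S,4aS,6S,8aR)-5-[(tert-butyldimethylsilyloxy)methylidene]-1,4a,6-trimethyldecahydronaphthalene-1-carboxylate (E/Z mixture) | CC(C)(C)[Si](C)(C)OC=C1[C@@H](C)CC[C@H]2[C@@](C)(C(=O)OC)CCC[C@]12C | intermediate
22 | methyl (1S,4aS,8aR)-5-formyl-1,4a,6-trimethyl-1,2,3,4,4a,7,8,8a-octahydronaphthalene-1-carboxylate | O=CC1=C(C)CC[C@H]2[C@@](C)(C(=O)OC)CCC[C@]12C | intermediate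
23 | methyl (1S,4aS,8aR)-5-ethenyl-1,4a,6-trimethyl-1,2,3,4,4a,7,8,8a-octahydronaphthalene-1-carboxylate | C=CC1=C(C)CC[C@H]2[C@@](C)(C(=O)OC)CCC[C@]12C | intermediate
24 | methyl (1S,4aS,8aR)-5-[2-(9-borabicyclo[3.3.1]nonan-9-yl)ethyl]-1,4a,6-trimethyl-1,2,3,4,4a,7,8,8a-octahydronaphthalene-1-carboxylate | C1CC2CCCC(C1)B2CCC1=C(C)CC[C@H]2[C@@](C)(C(=O)OC)CCC[C@]12C | intermediate
25 | methyl (1S,4aS,8aR)-5-[(3E)-5-hydroxy-3-methylpent-3-en-1-yl]-1,4a,6-trimethyl-1,2,3,4,4a,7,8,8a-octahydronaphthalene-1-carboxylate | OC/C=C(\C)CCC1=C(C)CC[C@H]2[C@@](C)(C(=O)OC)CCC[C@]12C | intermediate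
26 | (1S,4aS,8aR)-5-[(3E)-5-hydroxy-3-methylpent-3-en-1-yl]-1,4a,6-trimethyl-1,2,3,4,4a,7,8,8a-octahydronaphthalene-1-carboxylic acid | OC/C=C(\C)CCC1=C(C)CC[C@H]2[C@@](C)(C(=O)O)CCC[C@]12C | intermediate
27 | (1S,4aS,8aR)-5-[(3E)-5-acetoxy-3-methylpent-3-en-1-yl]-1,4a,6-trimethyl-1,2,3,4,4a,7,8,8a-octahydronaphthalene-1-carboxylic acid | CC(=O)OC/C=C(\C)CCC1=C(C)CC[C@H]2[C@@](C)(C(=O)O)CCC[C@]12C | target

**Step count and risks**

Total step count: 20. Longest linear sequence: 18 steps (steps 1, 2 and 5–20, from but-2-yn-1-ol); steps 3 and 4 are side branches.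

Steps most likely to fail:

1. Step 13 (key cycloaddition). The β,β-disubstituted enal may add so slowly that Lewis-acid-induced oligomerisation of the diene competes, or the two diene faces may be poorly discriminated in an early transition state. The fallback is an ionic Diels–Alder reaction that sets out from 18 and returns at 19. Compound 18 would be treated with 1,2-bis(trimethylsilyloxy)ethane and catalytic TMSOTf in CH2Cl2 at −78 °C to give the dioxolane acetal of the trienal F1. A further charge of TMSOTf at −78 to −40 °C should ionise the acetal and trigger a stepwise cationic cycloaddition in which C10 bonds to C5 first (chair closure of ring A, where the axial/equatorial preference at C4 is fully felt) and C8–C9 closes second, giving the cycloadduct dioxolane F2. Hydrolysis with aqueous HCl in THF returns 19.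

2. Step 6 (enzymatic desymmetrisation). The enzyme may hydrolyse the two enantiotopic ester groups of the bulky, poorly water-soluble diester with low discrimination or very slowly. The fallback is a classical resolution that sets out from 10 and returns at 11. One ester group of 10 would be saponified with 1 equiv KOH in MeOH to give the racemic half-ester F3. Salt formation with one enantiomer of 1-phenylethylamine and fractional crystallisation should give the 1-phenylethylammonium salt of the R acid F4 (the amine enantiomer with which this acid gives the less soluble salt is chosen by trial), while the antipodal S half-ester F5 stays in the mother liquor. Acidification of the salt returns 11.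

3. Step 16 (dehydrogenation). Palladation at the fully substituted enol ether carbon, flanked by the quaternary C10 and the branched C8, may be slower than protodesilylation back to 20, or β-hydride elimination may stall. The fallback is a selenoxide elimination that sets out from 21 and returns at 22. Compound 21 would be treated with PhSeCl in CH2Cl2 at −78 °C to give the 9α-phenylselanyl aldehyde F6, with selenium on the face opposite the C10 methyl and cis to the C8 hydrogen. Oxidation with H2O2/pyridine at 0 °C gives the selenoxide F7, which should undergo syn elimination towards C8 on warming to rt and give 22.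

Further compounds
F1 | step 13 | methyl (2S,3E,5E)-2-[(4E)-5-(1,3-dioxolan-2-yl)-4-methylpent-4-en-1-yl]-2-methylhepta-3,5-dienoate | C/C=C/C=C/[C@@](C)(C(=O)OC)CCC/C(C)=C/C1OCCO1
F2 | step 13 | methyl (1S,4aS,5S,6S,8aR)-5-(1,3-dioxolan-2-yl)-1,4a,6-trimethyl-1,2,3,4,4a,5,6,8a-octahydronaphthalene-1-carboxylate | O1CCOC1[C@H]3[C@@H](C)C=C[C@H]2[C@@](C)(C(=O)OC)CCC[C@]32C
F3 | step 6 | racemic (6E)-8-(tert-butyldimethylsilyloxy)-2-(methoxycarbonyl)-2,6-dimethyloct-6-enoic acid | COC(=O)C(C)(C(=O)O)CCC/C(C)=C/CO[Si](C)(C)C(C)(C)C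
F4 | step 6 | 1-phenylethylammonium (2R,6E)-8-(tert-butyldimethylsilyloxy)-2-(methoxycarbonyl)-2,6-dimethyloct-6-enoate (the amine, a single enantiomer, is drawn without its configuration) | COC(=O)[C@@](C)(C(=O)[O-])CCC/C(C)=C/CO[Si](C)(C)C(C)(C)C.CC([NH3+])c1ccccc1
F5 | step 6 | (2S,6E)-8-(tert-butyldimethylsilyloxy)-2-(methoxycarbonyl)-2,6-dimethyloct-6-enoic acid | COC(=O)[C@](C)(C(=O)O)CCC/C(C)=C/CO[Si](C)(C)C(C)(C)C
F6 | step 16 | methyl 5-formyl-1,4a,6-trimethyl-5-(phenylselanyl)decahydronaphthalene-1-carboxylate (9α-selanyl, labdane numbering) | O=C[C@@]1([Se]c2ccccc2)[C@@H](C)CC[C@H]3[C@@](C)(C(=O)OC)CCC[C@]13C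
F7 | step 16 | methyl 5-formyl-1,4a,6-trimethyl-5-(phenylseleninyl)decahydronaphthalene-1-carboxylate (selenoxide of F6) | O=C[C@@]1([Se](=O)c2ccccc2)[C@@H](C)CC[C@H]3[C@@](C)(C(=O)OC)CCC[C@]13C
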